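## Retrosynthetic overview

1. The target comes from its C6 triethylsilyl ether, and that from ring-closing metathesis at C1=C10 of an acyclic diene ester; the ten-membered carbocycle is closed last.
2. The diene comes from acylation and a reagent-controlled methallylboration of a C8 aldehyde (C8–C9 bond, C8 stereocentre).
3. The C8 aldehyde comes from an L-proline-catalysed anti cross-aldol of isovaleraldehyde onto an enantiopure epoxy aldehyde (C6–C7 bond, C6 and C7; new acceptor class).
4. The epoxy aldehyde comes from Shi epoxidation of an E-dienol (C4 and C5, first stereocentres), itself made by Negishi carboalumination of hex-5-en-1-yne.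
5. Ring order: oxirane first (step 2), ten-membered ring second (step 7).

Assumption: the SMILES is read as drawn, i.e. Z ring olefin, trans epoxide, 4R,5R,6R,7S,8R in germacrane numbering (C1=C10 olefin, C4–C5 epoxide, C6 OH, C7 isopropyl, C8 ester); this numbering is used for positions below.

## Route

Step 1
Reactants: 1 hex-5-en-1-yne
Product: 4 (2E)-3-methylhepta-2,6-dien-1-ol, via alkenylalane 2 (not isolated), via lithium alanate 3 (not isolated)
Conditions: AlMe3 (2 equiv), Cp2ZrCl2 (0.2 equiv), CH2Cl2, 0 °C to rt; n-BuLi, THF/hexane, −78 °C; (CH2O)n, −78 °C to rt; aq. HCl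
Reagents that add atoms: trimethylaluminium C[Al](C)C; paraformaldehyde (as formaldehyde) C=O
Why: Negishi zirconium-catalysed carboalumination adds methyl and aluminium syn across the terminal alkyne (methyl to the internal carbon, the isolated alkene does not react), and the derived alanate adds to formaldehyde with retention, so only the E allylic alcohol forms.

Step 2
Reactants: 4 (2E)-3-methylhepta-2,6-dien-1-ol
Product: 5 [(2R,3R)-3-(but-3-en-1-yl)-3-methyloxiran-2-yl]methanol
Conditions: Shi ketone (D-fructose-derived, 0.3 equiv), Oxone (2KHSO5·KHSO4·K2SO4), K2CO3, Bu4NHSO4 (cat.), MeCN/CH2(OMe)2, aq. Na2B4O7 buffer, 0 °C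
Reagents that add atoms: potassium peroxymonosulfate (active part of Oxone) [K+].[O-]S(=O)(=O)OO
Why: Shi asymmetric epoxidation: the chiral dioxirane formed from the ketone and KHSO5 transfers oxygen through a spiro transition state to the electron-rich E-trisubstituted olefin (the monosubstituted vinyl group is much slower), setting C4 and C5 as the 2R,3R trans-epoxide, the first stereocentres of the route.

Step 3
Reactants: 5 [(2R,3R)-3-(but-3-en-1-yl)-3-methyloxiran-2-yl]methanol
Product: 6 (2S,3R)-3-(but-3-en-1-yl)-3-methyloxirane-2-carbaldehyde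
Conditions: TEMPO (0.1 equiv), PhI(OAc)2 (1.2 equiv), CH2Cl2, rt
Reagents that add atoms: none
Why: TEMPO-catalysed oxidation with PhI(OAc)2 (oxoammonium mechanism) stops at the aldehyde under non-basic conditions, so the epoxide, its stereocentres and the alkene are untouched (the descriptor at C2 changes only because the CIP priorities change).

Step 4
Reactants: 6 (2S,3R)-3-(but-3-en-1-yl)-3-methyloxirane-2-carbaldehyde; 7 3-methylbutanal
Product: 9 (2S,3R)-3-[(2R,3R)-3-(but-3-en-1-yl)-3-methyloxiran-2-yl]-2-(propan-2-yl)-3-[(triethylsilyl)oxy]propanal, via aldol 8 (not isolated)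
Conditions: L-proline (0.2 equiv), DMF, 4 °C, 7 (3 equiv) added over 24 h; then imidazole, Et3SiCl, 0 °C
Reagents that add atoms: chlorotriethylsilane CC[Si](Cl)(CC)CC
Why: Proposed new method: an enamine-catalysed aldehyde–aldehyde cross-aldol in which an enantiopure trisubstituted α,β-epoxy aldehyde is the acceptor, a substrate class on which this reaction has, to my knowledge, not been shown. The epoxide carbon of 6 cannot form an enamine, so 6 can only act as the (α-oxygen-activated) electrophile. The L-proline enamine of 7 adds through the hydrogen-bonded Houk–List transition state to give the anti aldol with the 2S α-carbon. The catalyst-preferred aldehyde face is the polar Felkin–Anh/Cornforth face of 6 (attack anti to the epoxide C–O bond), so C6 and C7 are set as a matched pair. The closest known reactions are the proline-catalysed cross-aldol of aldehyde donors with α-branched or α-alkoxy aldehyde acceptors and the diarylprolinol-catalysed cross-aldol with ynals or glyoxylate. The labile β-hydroxy aldehyde 8 is silylated in the same flask.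

Step 5
Reactants: 9 (2S,3R)-3-[(2R,3R)-3-(but-3-en-1-yl)-3-methyloxiran-2-yl]-2-(propan-2-yl)-3-[(triethylsilyl)oxy]propanal
Product: 11 (1R,2R,3R)-1-[(2R,3R)-3-(but-3-en-1-yl)-3-methyloxiran-2-yl]-5-methyl-2-(propan-2-yl)-1-[(triethylsilyl)oxy]hex-5-en-3-ol, via borinate 10 (not isolated)
Conditions: (+)-Ipc2BOMe ((−)-α-pinene series), CH2=C(CH3)CH2MgCl, Et2O, −78 °C to rt; 9, −78 °C; then NaBO3·4H2O, THF/H2O, rt
Reagents that add atoms: 2-methylallylmagnesium chloride CC(=C)C[Mg]Cl
Why: Brown asymmetric allylboration: the B-(2-methylallyl)diisopinocampheylborane of the (−)-α-pinene series adds through a chair Zimmerman–Traxler transition state to the Re face of the aldehyde, so reagent control (against the weak Felkin preference of 9) sets C8 as R, anti to the isopropyl group and syn to the C6 oxygen; the borinate is cleaved under mild, weakly basic oxidative conditions.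

Step 6
Reactants: 11 (1R,2R,3R)-1-[(2R,3R)-3-(but-3-en-1-yl)-3-methyloxiran-2-yl]-5-methyl-2-(propan-2-yl)-1-[(triethylsilyl)oxy]hex-5-en-3-ol; 12 3,4,5-trimethoxybenzoyl chloride
Product: 13 (1R,2R,3R)-1-[(2R,3R)-3-(but-3-en-1-yl)-3-methyloxiran-2-yl]-5-methyl-2-(propan-2-yl)-1-[(triethylsilyl)oxy]hex-5-en-3-yl 3,4,5-trimethoxybenzoate
Conditions: Et3N, DMAP (0.3 equiv), CH2Cl2, rt
Reagents that add atoms: none
Why: DMAP-catalysed acylation (acylpyridinium intermediate) of the only free hydroxyl installs the aryl ester at C8 with retention; it is run at once so that the free C8 alcohol cannot open the epoxide.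

Step 7
Reactants: 13 (1R,2R,3R)-1-[(2R,3R)-3-(but-3-en-1-yl)-3-methyloxiran-2-yl]-5-methyl-2-(propan-2-yl)-1-[(triethylsilyl)oxy]hex-5-en-3-yl 3,4,5-trimethoxybenzoate
Product: 14 (1R,2R,3R,4R,6Z,10R)-6,10-dimethyl-3-(propan-2-yl)-2-[(triethylsilyl)oxy]-11-oxabicyclo[8.1.0]undec-6-en-4-yl 3,4,5-trimethoxybenzoate
Conditions: second-generation Grubbs catalyst RuCl2(=CHPh)(H2IMes)(PCy3) (10 mol%), toluene (1 mM), 80 °C, Ar purge
Reagents that add atoms: none
Why: Ring-closing metathesis: the ruthenium alkylidene formed at the monosubstituted alkene closes onto the 1,1-disubstituted alkene with loss of ethene; a Z double bond is less strained than E in a ten-membered ring, so the Z-trisubstituted olefin is expected, and no other alkene competes because the second one is already an epoxide.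

Step 8
Reactants: 14 (1R,2R,3R,4R,6Z,10R)-6,10-dimethyl-3-(propan-2-yl)-2-[(triethylsilyl)oxy]-11-oxabicyclo[8.1.0]undec-6-en-4-yl 3,4,5-trimethoxybenzoate
Product: 15 (1R,2R,3S,4R,6Z,10R)-2-hydroxy-6,10-dimethyl-3-(propan-2-yl)-11-oxabicyclo[8.1.0]undec-6-en-4-yl 3,4,5-trimethoxybenzoate
Conditions: HF·pyridine, pyridine, THF, 0 °C
Reagents that add atoms: none
Why: Fluoride-mediated Si–O cleavage (silyl ether deprotection) under buffered, near-neutral conditions removes the TES group without acid-promoted transannular opening of the epoxide or base-promoted 1,3-acyl migration, giving the target.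

## Compound list

1 | hex-5-en-1-yne | C#CCCC=C | starting material
2 | dimethyl[(1E)-2-methylhexa-1,5-dien-1-yl]alumane | C=CCC/C(C)=C/[Al](C)C | intermediate
3 | lithium butyl(dimethyl)[(1E)-2-methylhexa-1,5-dien-1-yl]aluminate | [Li+].C=CCC/C(C)=C/[Al-](C)(C)CCCC | intermediate
4 | (2E)-3-methylhepta-2,6-dien-1-ol | C=CCC/C(C)=C/CO | intermediate
5 | [(2R,3R)-3-(but-3-en-1-yl)-3-methyloxiran-2-yl]methanol | C=CCC[C@@]1(C)O[C@@H]1CO | intermediate
6 | (2S,3R)-3-(but-3-en-1-yl)-3-methyloxirane-2-carbaldehyde | C=CCC[C@@]1(C)O[C@@H]1C=O | intermediate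
7 | 3-methylbutanal | CC(C)CC=O | starting material
8 | (2S,3R)-3-[(2R,3R)-3-(but-3-en-1-yl)-3-methyloxiran-2-yl]-3-hydroxy-2-(propan-2-yl)propanal | C=CCC[C@@]1(C)O[C@@H]1[C@H](O)[C@H](C(C)C)C=O | intermediate
9 | (2S,3R)-3-[(2R,3R)-3-(but-3-en-1-yl)-3-methyloxiran-2-yl]-2-(propan-2-yl)-3-[(triethylsilyl)oxy]propanal | C=CCC[C@@]1(C)O[C@@H]1[C@H](O[Si](CC)(CC)CC)[C@H](C(C)C)C=O | intermediate
10 | (1R,2R,3R)-1-[(2R,3R)-3-(but-3-en-1-yl)-3-methyloxiran-2-yl]-5-methyl-2-(propan-2-yl)-1-[(triethylsilyl)oxy]hex-5-en-3-yl bis[(1S,2R,3S,5S)-2,6,6-trimethylbicyclo[3.1.1]heptan-3-yl]borinate | C=CCC[C@@]1(C)O[C@@H]1[C@H](O[Si](CC)(CC)CC)[C@H](C(C)C)[C@@H](CC(C)=C)OB([C@H]2C[C@H]3C[C@@H]([C@@H]2C)C3(C)C)[C@H]2C[C@H]3C[C@@H]([C@@H]2C)C3(C)C | intermediate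
11 | (1R,2R,3R)-1-[(2R,3R)-3-(but-3-en-1-yl)-3-methyloxiran-2-yl]-5-methyl-2-(propan-2-yl)-1-[(triethylsilyl)oxy]hex-5-en-3-ol | C=CCC[C@@]1(C)O[C@@H]1[C@H](O[Si](CC)(CC)CC)[C@H](C(C)C)[C@@H](CC(C)=C)O | intermediate
12 | 3,4,5-trimethoxybenzoyl chloride | COc1cc(C(=O)Cl)cc(OC)c1OC | starting material
13 | (1R,2R,3R)-1-[(2R,3R)-3-(but-3-en-1-yl)-3-methyloxiran-2-yl]-5-methyl-2-(propan-2-yl)-1-[(triethylsilyl)oxy]hex-5-en-3-yl 3,4,5-trimethoxybenzoate | C=CCC[C@@]1(C)O[C@@H]1[C@H](O[Si](CC)(CC)CC)[C@H](C(C)C)[C@@H](CC(C)=C)OC(=O)c1cc(OC)c(OC)c(OC)c1 | intermediate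
14 | (1R,2R,3R,4R,6Z,10R)-6,10-dimethyl-3-(propan-2-yl)-2-[(triethylsilyl)oxy]-11-oxabicyclo[8.1.0]undec-6-en-4-yl 3,4,5-trimethoxybenzoate | COc1cc(C(=O)O[C@@H]2C/C(C)=C\CC[C@@]3(C)O[C@@H]3[C@H](O[Si](CC)(CC)CC)[C@@H]2C(C)C)cc(OC)c1OC | intermediate
15 | (1R,2R,3S,4R,6Z,10R)-2-hydroxy-6,10-dimethyl-3-(propan-2-yl)-11-oxabicyclo[8.1.0]undec-6-en-4-yl 3,4,5-trimethoxybenzoate | COc1cc(C(=O)O[C@@H]2C/C(C)=C\CC[C@@]3(C)O[C@@H]3[C@H](O)[C@@H]2C(C)C)cc(OC)c1OC | target

## Step count and risks

Total step count: 8. Longest linear sequence: 8 steps (from 1; compounds 7 and 12 are bought).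

The three steps most likely to fail:

Step 4 (the proposed aldol). The risks are self-aldol of 7, slow addition to the hindered epoxy aldehyde, and attack of the amine on the epoxide. The fallback uses known chemistry, sets out from 6 and comes back to the route at 9. 2,6-Dimethylphenyl 3-methylbutanoate F1 (from 3-methylbutanoyl chloride and 2,6-dimethylphenol) is converted with LiN(i-Pr)2 in THF at −78 °C into its E lithium enolate and added to 6. This is a Heathcock anti-selective ester aldol; the aldehyde face is chosen by Felkin–Anh attack anti to the epoxide C–O bond. It gives 2,6-dimethylphenyl (2S,3R)-3-[(2R,3R)-3-(but-3-en-1-yl)-3-methyloxiran-2-yl]-3-hydroxy-2-(propan-2-yl)propanoate F2. Et3SiCl and imidazole give 2,6-dimethylphenyl (2S,3R)-3-[(2R,3R)-3-(but-3-en-1-yl)-3-methyloxiran-2-yl]-2-(propan-2-yl)-3-[(triethylsilyl)oxy]propanoate F3, and i-Bu2AlH at −78 °C reduces the aryl ester to aldehyde 9. The diastereoselectivity is expected to be lower than in the catalytic route, so chromatographic separation is likely needed.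

Step 5 (methallylboration). The reagent must override the intrinsic Felkin and 1,3-anti bias of 9, so the diastereomer ratio may be modest; the free C8 alcohol 11 is also sensitive to cyclisation onto the epoxide. The fallback sets out from 9 and comes back at 13, and uses the substrate bias instead of fighting it. The antipodal reagent from (−)-Ipc2BOMe ((+)-α-pinene series) adds in the matched sense to the Si face. This gives (1R,2R,3S)-1-[(2R,3R)-3-(but-3-en-1-yl)-3-methyloxiran-2-yl]-5-methyl-2-(propan-2-yl)-1-[(triethylsilyl)oxy]hex-5-en-3-yl bis[(1R,2S,3R,5R)-2,6,6-trimethylbicyclo[3.1.1]heptan-3-yl]borinate F4 (not isolated). NaBO3·4H2O cleaves it to the C8 epimer (1R,2R,3S)-1-[(2R,3R)-3-(but-3-en-1-yl)-3-methyloxiran-2-yl]-5-methyl-2-(propan-2-yl)-1-[(triethylsilyl)oxy]hex-5-en-3-ol F5. A Mitsunobu esterification (PPh3, diisopropyl azodicarboxylate, 3,4,5-trimethoxybenzoic acid, toluene) then inverts C8 and installs the ester in one operation, giving 13.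

Step 7 (ring-closing metathesis). A ten-membered ring with a trisubstituted olefin may give oligomers, and the E isomer may form alongside or instead of the Z isomer. The fallback sets out from 11 and comes back at 14, moving the ring closure ahead of the acylation. The chain then carries a free homoallylic hydroxyl next to the 1,1-disubstituted alkene instead of the bulky aryl ester. Ring-closing metathesis of 11 with the same ruthenium catalyst at high dilution gives (1R,2R,3R,4R,6Z,10R)-6,10-dimethyl-3-(propan-2-yl)-2-[(triethylsilyl)oxy]-11-oxabicyclo[8.1.0]undec-6-en-4-ol F6. F6 is then acylated with 12 (Et3N, DMAP) to give 14. This fallback does not by itself guarantee the Z geometry; that remains the main open risk of the route.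

## Further compounds

F1 | step 4 | 2,6-dimethylphenyl 3-methylbutanoate | CC(C)CC(=O)Oc1c(C)cccc1C
F2 | step 4 | 2,6-dimethylphenyl (2S,3R)-3-[(2R,3R)-3-(but-3-en-1-yl)-3-methyloxiran-2-yl]-3-hydroxy-2-(propan-2-yl)propanoate | C=CCC[C@@]1(C)O[C@@H]1[C@H](O)[C@H](C(C)C)C(=O)Oc1c(C)cccc1C
F3 | step 4 | 2,6-dimethylphenyl (2S,3R)-3-[(2R,3R)-3-(but-3-en-1-yl)-3-methyloxiran-2-yl]-2-(propan-2-yl)-3-[(triethylsilyl)oxy]propanoate | C=CCC[C@@]1(C)O[C@@H]1[C@H](O[Si](CC)(CC)CC)[C@H](C(C)C)C(=O)Oc1c(C)cccc1C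
F4 | step 5 | (1R,2R,3S)-1-[(2R,3R)-3-(but-3-en-1-yl)-3-methyloxiran-2-yl]-5-methyl-2-(propan-2-yl)-1-[(triethylsilyl)oxy]hex-5-en-3-yl bis[(1R,2S,3R,5R)-2,6,6-trimethylbicyclo[3.1.1]heptan-3-yl]borinate | C=CCC[C@@]1(C)O[C@@H]1[C@H](O[Si](CC)(CC)CC)[C@H](C(C)C)[C@H](CC(C)=C)OB([C@@H]2C[C@@H]3C[C@H]([C@H]2C)C3(C)C)[C@@H]2C[C@@H]3C[C@H]([C@H]2C)C3(C)C
F5 | step 5 | (1R,2R,3S)-1-[(2R,3R)-3-(but-3-en-1-yl)-3-methyloxiran-2-yl]-5-methyl-2-(propan-2-yl)-1-[(triethylsilyl)oxy]hex-5-en-3-ol | C=CCC[C@@]1(C)O[C@@H]1[C@H](O[Si](CC)(CC)CC)[C@H](C(C)C)[C@H](CC(C)=C)O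
F6 | step 7 | (1R,2R,3R,4R,6Z,10R)-6,10-dimethyl-3-(propan-2-yl)-2-[(triethylsilyl)oxy]-11-oxabicyclo[8.1.0]undec-6-en-4-ol | O[C@@H]1C/C(C)=C\CC[C@@]2(C)O[C@@H]2[C@H](O[Si](CC)(CC)CC)[C@@H]1C(C)C
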